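**Plan**

1. Retrosynthesis: after removal of the C17 methylene, the C6 acetate and the silyl ethers, the cuts are C8–C15 (ring D), C9–C11 (ring C), then C8=C9 and the C7–O20 ester bond (lactone ring B). This leaves ring-A diol 17 and side-chain acid 29.
2. In 17 the lactone carbonyl C6 and the carbinol carbon C20 are rejoined as the C6=C20 bond of cyclobutene 15. Compound 15 is then cut at C5–C6 and C10–C20 to give the ethynyl ether enone 14.
3. Enabling feature: on ring A the one-carbon arms C6 (on C5) and C20 (on C10) are cis, C6 is already bound to O19 in the oxolane ring C4–C19–O–C6–C5, and C10 is alpha to the C1 oxygen. Both arms are therefore the two carbons of an ethynyl ether hung on C19 and added across C5=C10 of a C1 enone.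
4. Forward ring order: ring A (Diels–Alder), oxolane plus cyclobutene (photocycloaddition), cyclobutene opened by ozone, lactone ring B (esterification, Horner–Wadsworth–Emmons), ring C (SmI2), ring D (Pd(OAc)2), then adjustment of C6, C15 and C17.
5. Stereochemistry: C4 comes from a TADDOL-catalysed Diels–Alder reaction, C5 and C10 from the tether, C1 from hydride delivery directed by the C20 hydroxyl, and C13 from an Evans alkylation. C9 and C11 come from the ketyl cyclisation under control of C10, C8 from the reach of the C13 allyl arm, and C6 from acylation of the lactol on its convex face.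
6. C9 rides through the key step as CH2OTBS. An ether survives the n-BuLi that makes the alkynyl ether, and it keeps C9 and C20 distinguishable after ring opening.

Key step: step 9

Conventions: atom numbers are those of ent-kaurane. On ring A, alpha is the face that carries C19, C6 and C20, and beta is the face of C18, H5 and C9. On ring C, beta is the face of H9 and of the C15–C16 bridge. TBS = tert-butyldimethylsilyl, TES = triethylsilyl.

The TADDOL is used as the enantiomer that delivers the (1R)-aldehyde 3.

**Route**

Step 1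
Reactants: 1 methacrolein; 2 (E)-1-(dimethylamino)-3-(tert-butyldimethylsilyloxy)buta-1,3-diene
Product: 4 [(1R,2S)-2-(dimethylamino)-1-methyl-4-(tert-butyldimethylsilyloxy)cyclohex-3-en-1-yl]methanol, via cycloadduct aldehyde 3 (not isolated)
Conditions: 1-naphthyl-TADDOL (20 mol %) of the enantiomeric series that gives (1R,2S)-3, toluene, −80 °C; then LiAlH4, Et2O, −78 °C → rt
Reagents that add atoms: none
Why: Hydrogen-bond-catalysed asymmetric Diels–Alder reaction in which the 1-amino group fixes the regiochemistry (C5–N next to the new quaternary C4), the chiral diol bound to the aldehyde oxygen shields one face of methacrolein and so sets C4, and LiAlH4 then reduces only the aldehyde to the C19 alcohol while the enone stays masked as a beta-amino silyl enol ether.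

Step 2
Reactants: 4 masked-enone alcohol; 5 trichloroethylene
Product: 6 (E)-1,2-dichlorovinyl ether of 4 (C19–O–CCl=CHCl; silyl enol ether and amine unchanged)
Conditions: KH, THF, 0 °C; then Cl2C=CHCl, −78 °C → rt
Reagents that add atoms: trichloroethylene (5), ClC=C(Cl)Cl
Why: Addition of the alkoxide to dichloroacetylene formed in situ is the standard entry to 1,2-dichlorovinyl ethers, anti addition gives the E isomer, and the silyl enol ether and tertiary amine offer the base no acidic or electrophilic site at this temperature.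

Step 3
Reactants: 6 dichlorovinyl ether with masked enone
Product: 7 (4R)-4-{[(E)-1,2-dichloroethenyl]oxymethyl}-4-methylcyclohex-2-en-1-one
Conditions: HF (48 % aq), MeCN, 0 °C → rt
Reagents that add atoms: none
Why: Acidic desilylation followed by E1cB loss of dimethylamine from the beta-amino ketone unmasks the enone, and the electron-poor dichlorovinyl ether is inert to dilute acid.

Step 4
Reactants: 7 enone; 8 formaldehyde
Product: 9 (4R)-4-{[(E)-1,2-dichloroethenyl]oxymethyl}-2-(hydroxymethyl)-4-methylcyclohex-2-en-1-one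
Conditions: HCHO (37 % aq), DMAP, THF/H2O, rt
Reagents that add atoms: formaldehyde (8), C=O
Why: Morita–Baylis–Hillman hydroxymethylation, known though slow for 4,4-dialkylcyclohexenones, places C9 on C10 in one operation without strong base.

Step 5
Reactants: 9 hydroxymethyl enone
Product: 10 (4R)-2-[(tert-butyldimethylsilyloxy)methyl]-4-{[(E)-1,2-dichloroethenyl]oxymethyl}-4-methylcyclohex-2-en-1-one
Conditions: TBSCl, imidazole, CH2Cl2, 0 °C → rt
Reagents that add atoms: tert-butyldimethylsilyl chloride, CC(C)(C)[Si](C)(C)Cl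
Why: Standard silylation of a primary allylic alcohol gives a C9 ether that tolerates organolithium, light and ozone.

Step 6
Reactants: 10 silyloxymethyl enone
Product: 11 (4R)-2-[(tert-butyldimethylsilyloxy)methyl]-4-{[(E)-1,2-dichloroethenyl]oxymethyl}-4-methylcyclohex-2-en-1-ol (C1 epimers)
Conditions: NaBH4, CeCl3·7H2O, MeOH, −78 → 0 °C
Reagents that add atoms: none
Why: Luche 1,2-reduction stores the ketone as a carbinol so that n-BuLi can be used next, and the C1 epimers need no separation because C1 is reoxidised in step 8.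

Step 7
Reactants: 11 allylic alcohol
Product: 13 (4R)-2-[(tert-butyldimethylsilyloxy)methyl]-4-[(ethynyloxy)methyl]-4-methylcyclohex-2-en-1-ol (C1 epimers), via dilithiated alkynyl ether 12 (not isolated)
Conditions: n-BuLi (3.5 equiv), THF, −78 → −40 °C; then MeOH, −78 °C
Reagents that add atoms: none
Why: Elimination of HCl to the chloroalkynyl ether and Cl/Li exchange (the dichlorovinyl ether route to alkynyl ethers) proceed with the carbinol protected as its lithium alkoxide, and since C19 is attached to the quaternary C4 the ether has no beta-hydrogen and cannot lose ketene by a retro-ene path.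

Step 8
Reactants: 13 ethynyl ether alcohol
Product: 14 (4R)-2-[(tert-butyldimethylsilyloxy)methyl]-4-[(ethynyloxy)methyl]-4-methylcyclohex-2-en-1-one
Conditions: MnO2, CH2Cl2, rt
Reagents that add atoms: none
Why: Allylic alcohol oxidation with neutral, heterogeneous MnO2 restores the enone without exposing the acid-sensitive ethynyl ether to acid or electrophiles.

Step 9
Reactants: 14 ethynyl ether enone
Product: 15 tricyclic alkoxycyclobutene (C1 ketone; cyclobutene C5–C6=C20–C10 and oxolane C4–C19–O–C6–C5 both on the alpha face; 4-CH3, 5-H and 10-CH2OTBS beta)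
Conditions: hν (365 nm LED), degassed MeCN (3 mM), base-washed Pyrex, 0 °C
Reagents that add atoms: none
Why: Proposed new method: excitation of the enone and intersystem crossing give the twisted triplet, whose beta carbon C5 attacks the oxygen-bearing alkyne carbon C6, and the resulting 1,4-biradical (alpha-keto radical at C10, vinyl radical at C20) forms the C10–C20 bond after spin inversion. The closest known reaction type is the intramolecular enone–alkyne [2+2] photocycloaddition of cyclohexenones that carry a three-atom alkynyl tether, which gives ring-fused cyclobutenes, whereas an alkynyl ether as the alkyne partner has not been shown. The oxolane ring (C4–C19–O–C6–C5) closes in the 5-exo-dig mode in the first bond formation and the cyclobutene (C5–C6=C20–C10) closes by recombination of the 1,4-biradical. C5 is set because the C19–O arm can bring C6 only to the enone face on which it stands at the C4 stereocentre, and C10 is set because a cyclobutene fused to a six-membered ring must be cis, so C20 ends on the face of C6 and the CH2OTBS arm on the opposite face. The step needs straight (C5–C6 and C10–C20) rather than crossed regiochemistry, which the three-atom tether secures through the preference for a five-membered first ring, while the polar thermal addition of the ynol ether (C20 to C5) is geometrically impossible within this tether. It also needs the beta,gamma-unsaturated ketone product to survive, which is why only the long-wavelength enone band is irradiated and the run is stopped at full conversion.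

Step 10
Reactants: 15 alkoxycyclobutene
Product: 17 6,19-lactone diol (1beta-OH; 10alpha-CH2OH = C20; 10beta-CH2OTBS = C9; 5beta-H), via keto-aldehyde lactone 16 (not isolated)
Conditions: O3, CH2Cl2, −78 °C; PPh3, −78 °C → rt; then Me4NBH(OAc)3, MeCN/AcOH, −30 → 0 °C
Reagents that add atoms: ozone, [O-][O+]=O
Why: Ozonolysis of the strained enol ether turns the oxygen-bearing C6 into the lactone carbonyl and C20 into an aldehyde, and in the following Evans–Saksena reduction the aldehyde is reduced first and the axial C20 alkoxyborohydride then delivers hydride to the alpha face of the C1 ketone, which sets the beta (axial) C1 hydroxyl.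

Step 11
Reactants: 18 methyl 4,4-dimethoxybutanoate; 19 (R)-4-benzyl-1,3-oxazolidin-2-one
Product: 22 (4R)-4-benzyl-3-(4,4-dimethoxybutanoyl)-1,3-oxazolidin-2-one, via lithium 4,4-dimethoxybutanoate 20 (not isolated), via pivalic mixed anhydride 21 (not isolated)
Conditions: LiOH, THF/H2O, rt, evaporate to dryness; t-BuCOCl, THF, −20 °C; then 19, LiCl, Et3N, −20 °C → rt
Reagents that add atoms: none
Why: Mixed-anhydride N-acylation of the auxiliary starts from the carboxylate salt, so the free acetal acid, which would cyclise, is never formed.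

Step 12
Reactants: 22 acyl oxazolidinone; 23 allyl iodide
Product: 24 (4R)-4-benzyl-3-[(2R)-2-(2,2-dimethoxyethyl)pent-4-enoyl]-1,3-oxazolidin-2-one
Conditions: NaN(SiMe3)2, THF, −78 °C; allyl iodide, −78 → −40 °C
Reagents that add atoms: allyl iodide (23), C=CCI
Why: Evans asymmetric alkylation, in which the chelated Z-enolate is attacked on the face away from the benzyl group, sets C13 as R.

Step 13
Reactants: 24 allylated imide
Product: 25 (2R)-2-(2,2-dimethoxyethyl)pent-4-en-1-ol
Conditions: LiBH4, MeOH (1 equiv), Et2O, 0 °C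
Reagents that add atoms: none
Why: Reductive removal of the auxiliary with LiBH4 gives the C14 alcohol without touching C13, the acetal or the alkene.

Step 14
Reactants: 25 primary alcohol
Product: 26 (4R)-4-(iodomethyl)-6,6-dimethoxyhex-1-ene
Conditions: I2, PPh3, imidazole, CH2Cl2, 0 °C
Reagents that add atoms: iodine, II
Why: Appel-type iodination under imidazole buffering converts the primary alcohol into the iodide and spares the acetal.

Step 15
Reactants: 26 iodide; 27 triethyl phosphonoacetate
Product: 28 ethyl (4R)-2-(diethoxyphosphoryl)-4-(2,2-dimethoxyethyl)hept-6-enoate (C2 = C8 epimers)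
Conditions: NaH, DMF, 0 °C; then 26, 60 °C
Reagents that add atoms: none
Why: SN2 alkylation of the stabilised phosphonoacetate anion by a primary iodide forms C8–C14, and the C8 epimers converge in step 21.

Step 16
Reactants: 28 phosphonate ester
Product: 29 (4R)-2-(diethoxyphosphoryl)-4-(2,2-dimethoxyethyl)hept-6-enoic acid (C8 epimers)
Conditions: LiOH, THF/EtOH/H2O, rt; then 1 M HCl to pH 4, 0 °C
Reagents that add atoms: lithium hydroxide, [Li+].[OH-]
Why: Saponification cleaves the carboxylic ester selectively because diethyl phosphonates resist dilute hydroxide, and the cold, mild acidification keeps the acetal.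

Step 17
Reactants: 17 lactone diol; 29 phosphono acid
Product: 30 C20 ester of 17 with acid 29 (1beta-OH free; C9 as OTBS; C8 epimers)
Conditions: EDC·HCl, DMAP (cat.), CH2Cl2, 0 °C → rt
Reagents that add atoms: none
Why: Steglich-type esterification acylates the primary C20 hydroxyl much faster than the axial, neopentyl C1 hydroxyl and is mild enough to leave the 6,19-lactone in place.

Step 18
Reactants: 30 silyl ether ester
Product: 31 C9,C1-diol (30 without the TBS group)
Conditions: Bu4NF, AcOH (1:1), THF, 0 °C → rt
Reagents that add atoms: none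
Why: Buffered fluoride desilylation frees C9–OH under near-neutral conditions, so neither the acetal is hydrolysed nor the acyl group moved from O20 to O9.

Step 19
Reactants: 31 diol
Product: 32 C9 aldehyde (1beta-OH free)
Conditions: TEMPO (20 mol %), PhI(OAc)2, CH2Cl2, rt
Reagents that add atoms: none
Why: Oxoammonium (TEMPO) oxidation is selective for the primary alcohol over the hindered axial secondary one, and the non-enolisable beta-hydroxy aldehyde is safe from retro-aldol cleavage in the absence of base.

Step 20
Reactants: 32 hydroxy aldehyde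
Product: 33 C9 aldehyde 1beta-triethylsilyl ether
Conditions: Et3SiOTf (1.2 equiv), 2,6-lutidine, CH2Cl2, −78 °C
Reagents that add atoms: triethylsilyl triflate, CC[Si](CC)(CC)OS(=O)(=O)C(F)(F)F
Why: Silyl triflate silylation caps the hindered C1 hydroxyl at a temperature at which the dimethyl acetal is not yet activated, and so blocks retro-aldol cleavage and 1,7-translactonisation later on.

Step 21
Reactants: 33 aldehyde phosphonate
Product: 34 spiro alpha,beta-unsaturated delta-lactone (ring B; C8=C9) with the side chain C14–C13(allyl)–C12–C11H(OMe)2 on C8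
Conditions: LiCl, DBU, MeCN, rt
Reagents that add atoms: none
Why: Intramolecular Horner–Wadsworth–Emmons olefination under Masamune–Roush conditions closes the six-membered lactone, whose ring allows only the required alkene geometry and merges both C8 epimers.

Step 22
Reactants: 34 acetal lactone
Product: 36 C11 aldehyde of 34, via methoxyalkyl lutidinium triflate 35 (not isolated)
Conditions: Et3SiOTf (2 equiv), 2,6-lutidine (3 equiv), CH2Cl2, 0 °C; then H2O
Reagents that add atoms: water, O
Why: Silyl triflate/lutidine cleavage of an aldehyde acetal through its pyridinium-type salt works under weakly basic conditions and therefore leaves the C1 triethylsilyl ether untouched.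

Step 23
Reactants: 36 aldehyde
Product: 37 ring-C carbinol (11alpha-OH; 9beta-H; 8beta-H; 13beta-allyl)
Conditions: SmI2, LiBr, t-BuOH, THF, −78 °C
Reagents that add atoms: none
Why: SmI2-mediated ketyl–olefin cyclisation (6-endo-trig) in which C11 adds to C9 on the lactone face flanked by C1–H rather than by the equatorial C6 (setting C9), through a chair with C10 and the allyl group equatorial and the ketyl oxygen axial, held by trivalent samarium to the lactone carbonyl and kept away from the axial C1 silyl ether (setting C11), while protonation at C8 gives the cis-fused lactone, a centre that is remade in step 26.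

Step 24
Reactants: 37 carbinol
Product: 38 1,11-bis(triethylsilyl) ether of 37
Conditions: Et3SiOTf, 2,6-lutidine, CH2Cl2, −78 → 0 °C
Reagents that add atoms: triethylsilyl triflate, CC[Si](CC)(CC)OS(=O)(=O)C(F)(F)F
Why: Silylation under non-basic conditions protects C11–OH before any alkoxide could attack the nearby C7 carbonyl.

Step 25
Reactants: 38 bis-silyl ether
Product: 39 tert-butyldimethylsilyl ketene acetal of the delta-lactone (C7(OTBS)=C8)
Conditions: KN(SiMe3)2, TBSCl, THF/DMPU, −78 → 0 °C
Reagents that add atoms: tert-butyldimethylsilyl chloride, CC(C)(C)[Si](C)(C)Cl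
Why: Kinetic enolisation and O-silylation take place at C8–H because the only other alpha-hydrogen, C5–H of the gamma-lactone, lies buried between the quaternary C4 and C10.

Step 26
Reactants: 39 silyl ketene acetal
Product: 40 bicyclo[3.2.1]octane with 15-methylene group (ring D closed; C8 quaternary; 6,19-lactone intact)
Conditions: Pd(OAc)2 (1 equiv), AcOH (0.5 equiv), DMSO, 45 °C
Reagents that add atoms: none
Why: Saegusa-type oxidative cycloalkenylation, in which the palladium enolate adds 5-exo-trig to the allyl alkene and beta-hydride elimination leaves the exocyclic methylene, forms C8–C15, and C8 is set because the allyl arm on the beta face of C13 can reach only the beta face of C8.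

Step 27
Reactants: 40 bis-lactone
Product: 41 6,19-lactol of 40 (C6 anomers in equilibrium; exo-OH drawn)
Conditions: i-Bu2AlH (1.1 equiv), CH2Cl2, −78 °C; aq. work-up
Reagents that add atoms: none
Why: Partial lactone reduction with one equivalent of i-Bu2AlH should pick the gamma-lactone carbonyl C6, open on the convex face of the cis-fused bicycle, over C7, which is flanked by the quaternary bridgehead C8.

Step 28
Reactants: 41 lactol
Product: 42 C6 acetate (OAc on the convex face; trans to C10; cis to H5)
Conditions: Ac2O, pyridine, DMAP (cat.), CH2Cl2, 0 °C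
Reagents that add atoms: acetic anhydride, CC(=O)OC(C)=O
Why: Acetylation of the ring-chain equilibrating lactol traps the less hindered exo anomer, which sets C6, while C1 and C11 stay silylated.

Step 29
Reactants: 42 methylene acetate
Product: 43 15-ketone
Conditions: O3, CH2Cl2, −78 °C; PPh3, −78 °C → rt
Reagents that add atoms: ozone, [O-][O+]=O
Why: Ozonolysis of the only alkene removes the extra carbon and installs the C15 ketone.

Step 30
Reactants: 43 ketone
Product: 44 1,11-bis(triethylsilyl) ether of the target (16-methylene-15-ketone)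
Conditions: CH2(NMe2)2, Ac2O, DMF, 95 °C
Reagents that add atoms: bis(dimethylamino)methane, CN(C)CN(C)C
Why: Mannich-type alpha-methylenation through the iminium acetate made in situ can occur only at C16, the sole enolisable position of the ketone, and the base-free medium with excess Ac2O preserves the C6 acetate.

Step 31
Reactants: 44 bis-silyl ether
Product: 45 target
Conditions: HF·pyridine, THF, 0 °C
Reagents that add atoms: none
Why: Buffered fluoride cleavage removes the two triethylsilyl ethers under conditions that leave the enone, the lactone and the acetal acetate intact.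

**Compound list**

1 | methacrolein | C=C(C)C=O | starting material
2 | (E)-1-(dimethylamino)-3-(tert-butyldimethylsilyloxy)buta-1,3-diene | C=C(O[Si](C)(C)C(C)(C)C)/C=C/N(C)C | starting material
3 | (1R,2S)-2-(dimethylamino)-1-methyl-4-(tert-butyldimethylsilyloxy)cyclohex-3-ene-1-carbaldehyde | O=C[C@]1(C)CCC(O[Si](C)(C)C(C)(C)C)=C[C@@H]1N(C)C | intermediate
4 | [(1R,2S)-2-(dimethylamino)-1-methyl-4-(tert-butyldimethylsilyloxy)cyclohex-3-en-1-yl]methanol | OC[C@]1(C)CCC(O[Si](C)(C)C(C)(C)C)=C[C@@H]1N(C)C | intermediate
5 | trichloroethylene | ClC=C(Cl)Cl | starting material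
6 | (E)-1,2-dichlorovinyl ether of 4 | Cl/C=C(/Cl)OC[C@]1(C)CCC(O[Si](C)(C)C(C)(C)C)=C[C@@H]1N(C)C | intermediate
7 | (4R)-4-{[(E)-1,2-dichloroethenyl]oxymethyl}-4-methylcyclohex-2-en-1-one | Cl/C=C(/Cl)OC[C@]1(C)CCC(=O)C=C1 | intermediate
8 | formaldehyde | C=O | starting material
9 | (4R)-4-{[(E)-1,2-dichloroethenyl]oxymethyl}-2-(hydroxymethyl)-4-methylcyclohex-2-en-1-one | Cl/C=C(/Cl)OC[C@]1(C)CCC(=O)C(CO)=C1 | intermediate
10 | (4R)-2-[(tert-butyldimethylsilyloxy)methyl]-4-{[(E)-1,2-dichloroethenyl]oxymethyl}-4-methylcyclohex-2-en-1-one | Cl/C=C(/Cl)OC[C@]1(C)CCC(=O)C(CO[Si](C)(C)C(C)(C)C)=C1 | intermediate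
11 | allylic alcohol from 10 (C1 epimers) | Cl/C=C(/Cl)OC[C@]1(C)CCC(O)C(CO[Si](C)(C)C(C)(C)C)=C1 | intermediate
12 | dilithiated alkynyl ether (C20–Li, O1–Li) | [Li]C#COC[C@]1(C)CCC(O[Li])C(CO[Si](C)(C)C(C)(C)C)=C1 | intermediate
13 | (4R)-2-[(tert-butyldimethylsilyloxy)methyl]-4-[(ethynyloxy)methyl]-4-methylcyclohex-2-en-1-ol (C1 epimers) | C#COC[C@]1(C)CCC(O)C(CO[Si](C)(C)C(C)(C)C)=C1 | intermediate
14 | (4R)-2-[(tert-butyldimethylsilyloxy)methyl]-4-[(ethynyloxy)methyl]-4-methylcyclohex-2-en-1-one | C#COC[C@]1(C)CCC(=O)C(CO[Si](C)(C)C(C)(C)C)=C1 | intermediate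
15 | tricyclic alkoxycyclobutene photoadduct | CC(C)(C)[Si](C)(C)OC[C@@]12C(=O)CC[C@@]3(C)COC(=C1)[C@@H]23 | intermediate
16 | keto-aldehyde 6,19-lactone | CC(C)(C)[Si](C)(C)OC[C@]1(C=O)C(=O)CC[C@@]2(C)COC(=O)[C@@H]12 | intermediate
17 | 6,19-lactone diol (1beta-OH, C20–OH, C9–OTBS) | CC(C)(C)[Si](C)(C)OC[C@]1(CO)[C@H](O)CC[C@@]2(C)COC(=O)[C@@H]12 | intermediate
18 | methyl 4,4-dimethoxybutanoate | COC(=O)CCC(OC)OC | starting material
19 | (R)-4-benzyl-1,3-oxazolidin-2-one | O=C1OC[C@@H](Cc2ccccc2)N1 | starting material
20 | lithium 4,4-dimethoxybutanoate | [Li+].[O-]C(=O)CCC(OC)OC | intermediate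
21 | 4,4-dimethoxybutanoic pivalic anhydride | CC(C)(C)C(=O)OC(=O)CCC(OC)OC | intermediate
22 | (4R)-4-benzyl-3-(4,4-dimethoxybutanoyl)-1,3-oxazolidin-2-one | COC(OC)CCC(=O)N1[C@H](Cc2ccccc2)COC1=O | intermediate
23 | allyl iodide | C=CCI | starting material
24 | (4R)-4-benzyl-3-[(2R)-2-(2,2-dimethoxyethyl)pent-4-enoyl]-1,3-oxazolidin-2-one | C=CC[C@H](CC(OC)OC)C(=O)N1[C@H](Cc2ccccc2)COC1=O | intermediate
25 | (2R)-2-(2,2-dimethoxyethyl)pent-4-en-1-ol | C=CC[C@H](CC(OC)OC)CO | intermediate
26 | (4R)-4-(iodomethyl)-6,6-dimethoxyhex-1-ene | C=CC[C@H](CC(OC)OC)CI | intermediate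
27 | triethyl phosphonoacetate | CCOC(=O)CP(=O)(OCC)OCC | starting material
28 | ethyl (4R)-2-(diethoxyphosphoryl)-4-(2,2-dimethoxyethyl)hept-6-enoate | CCOC(=O)C(C[C@H](CC=C)CC(OC)OC)P(=O)(OCC)OCC | intermediate
29 | (4R)-2-(diethoxyphosphoryl)-4-(2,2-dimethoxyethyl)hept-6-enoic acid | OC(=O)C(C[C@H](CC=C)CC(OC)OC)P(=O)(OCC)OCC | intermediate
30 | C20 ester of 17 with 29 | CC(C)(C)[Si](C)(C)OC[C@]1(COC(=O)C(C[C@H](CC=C)CC(OC)OC)P(=O)(OCC)OCC)[C@H](O)CC[C@@]2(C)COC(=O)[C@@H]12 | intermediate
31 | C9,C1-diol ester | OC[C@]1(COC(=O)C(C[C@H](CC=C)CC(OC)OC)P(=O)(OCC)OCC)[C@H](O)CC[C@@]2(C)COC(=O)[C@@H]12 | intermediate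
32 | C9 aldehyde, 1beta-OH | O=C[C@]1(COC(=O)C(C[C@H](CC=C)CC(OC)OC)P(=O)(OCC)OCC)[C@H](O)CC[C@@]2(C)COC(=O)[C@@H]12 | intermediate
33 | C9 aldehyde, 1beta-OTES | O=C[C@]1(COC(=O)C(C[C@H](CC=C)CC(OC)OC)P(=O)(OCC)OCC)[C@H](O[Si](CC)(CC)CC)CC[C@@]2(C)COC(=O)[C@@H]12 | intermediate
34 | spiro unsaturated delta-lactone, C11 dimethyl acetal | C=CC[C@H](CC(OC)OC)CC1=C[C@]2(COC1=O)[C@H](O[Si](CC)(CC)CC)CC[C@@]3(C)COC(=O)[C@@H]23 | intermediate
35 | C11 methoxyalkyl 2,6-lutidinium triflate | C=CC[C@H](CC(OC)[n+]1c(C)cccc1C)CC1=C[C@]2(COC1=O)[C@H](O[Si](CC)(CC)CC)CC[C@@]3(C)COC(=O)[C@@H]23.[O-]S(=O)(=O)C(F)(F)F | intermediate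
36 | spiro unsaturated delta-lactone, C11 aldehyde | C=CC[C@H](CC=O)CC1=C[C@]2(COC1=O)[C@H](O[Si](CC)(CC)CC)CC[C@@]3(C)COC(=O)[C@@H]23 | intermediate
37 | ring-C carbinol (11alpha-OH, 9beta-H, 8beta-H, 13beta-allyl) | C=CC[C@@H]1C[C@@H](O)[C@H]2[C@]3(COC(=O)[C@H]2C1)[C@H](O[Si](CC)(CC)CC)CC[C@@]4(C)COC(=O)[C@@H]34 | intermediate
38 | 1,11-bis(triethylsilyl) ether of 37 | C=CC[C@@H]1C[C@@H](O[Si](CC)(CC)CC)[C@H]2[C@]3(COC(=O)[C@H]2C1)[C@H](O[Si](CC)(CC)CC)CC[C@@]4(C)COC(=O)[C@@H]34 | intermediate
39 | silyl ketene acetal of 38 | C=CC[C@@H]1C[C@@H](O[Si](CC)(CC)CC)[C@H]2[C@]3(COC(O[Si](C)(C)C(C)(C)C)=C2C1)[C@H](O[Si](CC)(CC)CC)CC[C@@]4(C)COC(=O)[C@@H]34 | intermediate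
40 | 15-methylene bicyclo[3.2.1]octane bis-lactone | C=C1[C@]23C[C@H](C1)C[C@@H](O[Si](CC)(CC)CC)[C@H]2[C@]1(COC3=O)[C@H](O[Si](CC)(CC)CC)CC[C@@]2(C)COC(=O)[C@H]21 | intermediate
41 | 6,19-lactol | C=C1[C@]23C[C@H](C1)C[C@@H](O[Si](CC)(CC)CC)[C@H]2[C@]1(COC3=O)[C@H](O[Si](CC)(CC)CC)CC[C@@]2(C)CO[C@H](O)[C@H]21 | intermediate
42 | C6 acetate | C=C1[C@]23C[C@H](C1)C[C@@H](O[Si](CC)(CC)CC)[C@H]2[C@]1(COC3=O)[C@H](O[Si](CC)(CC)CC)CC[C@@]2(C)CO[C@H](OC(C)=O)[C@H]21 | intermediate
43 | 15-ketone | O=C1[C@]23C[C@H](C1)C[C@@H](O[Si](CC)(CC)CC)[C@H]2[C@]1(COC3=O)[C@H](O[Si](CC)(CC)CC)CC[C@@]2(C)CO[C@H](OC(C)=O)[C@H]21 | intermediate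
44 | 1,11-bis(triethylsilyl) ether of the target | C=C1C(=O)[C@]23C[C@H]1C[C@@H](O[Si](CC)(CC)CC)[C@H]2[C@]1(COC3=O)[C@H](O[Si](CC)(CC)CC)CC[C@@]2(C)CO[C@H](OC(C)=O)[C@H]21 | intermediate
45 | target | C=C1C(=O)[C@]23C[C@H]1C[C@@H](O)[C@H]2[C@]1(COC3=O)[C@H](O)CC[C@@]2(C)CO[C@H](OC(C)=O)[C@H]21 | target

**Step count**

Total step count: 31.
Longest linear sequence: 25 steps (steps 1–10 and 17–31). The side chain takes steps 11–16.

**Steps most likely to fail**

**Step 9.**
- What may go wrong:
  - The electron-rich alkynyl ether may quench the enone triplet by charge transfer.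
  - The vinyl radical end of the biradical may abstract hydrogen instead of closing.
  - The strained alkoxycyclobutene may be consumed by secondary photolysis.
- Fallback: it sets out from 10, which already holds the enone and the (E)-1,2-dichlorovinyl ether.
  - Irradiation of 10 under the conditions of step 9 is an intramolecular enone–alkene [2+2] photocycloaddition with a 1,2-dichloroalkene as acetylene equivalent, a known pairing.
  - It should give the 6,20-dichlorocyclobutane F1 with the same C5–C6 and C10–C20 bonds.
  - Activated Zn in THF/EtOH then removes the two vicinal chlorines.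
  - The route is rejoined at 15, and steps 6 to 8 fall away.

**Step 27.**
- What may go wrong: the hydride may attack the delta-lactone carbonyl C7 as well, or the lactol may be reduced further, because two lactones compete for one equivalent of reagent.
- Fallback: it sets out from 39, in which the delta-lactone is masked as its silyl ketene acetal and C6 is the only carbonyl group.
  - i-Bu2AlH (CH2Cl2, −78 °C) gives the ketene acetal lactol F4.
  - Ac2O/pyridine/DMAP gives the ketene acetal C6 acetate F5.
  - Pd(OAc)2 in DMSO closes ring D as in step 26.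
  - The route is rejoined at 42.

**Step 26.**
- What may go wrong: the ring-C chair must flip to place both C10 and the allyl arm axial before C8–C15 can form, so protodesilylation of the ketene acetal back to 38 may outrun carbopalladation.
- Fallback: it sets out from 38.
  - KN(SiMe3)2 followed by PhSeCl gives the C8 phenylselanyl lactone F2.
  - Sunlamp irradiation in benzene with (Bu3Sn)2 as initiator brings about a phenylselanyl-group-transfer 5-exo-trig radical cyclisation to the primary selenide F3.
  - H2O2 oxidation with selenoxide syn elimination installs the exocyclic methylene.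
  - The route is rejoined at 40.

**Further compounds**

F1 | step 9 | 6,20-dichlorocyclobutane analogue of 15 (6-Cl cis to H5; C20 epimers) | CC(C)(C)[Si](C)(C)OC[C@@]12C(=O)CC[C@@]3(C)CO[C@@](Cl)(C1Cl)[C@@H]23
F2 | step 26 | C8 phenylselanyl derivative of 38 (C8 epimers) | C=CC[C@@H]1C[C@@H](O[Si](CC)(CC)CC)[C@H]2[C@]3(COC(=O)C2([Se]c2ccccc2)C1)[C@H](O[Si](CC)(CC)CC)CC[C@@]4(C)COC(=O)[C@@H]34
F3 | step 26 | 15-(phenylselanylmethyl) bicyclo[3.2.1]octane bis-lactone (C15 epimers) | c1ccc(cc1)[Se]CC1[C@]23C[C@H](C1)C[C@@H](O[Si](CC)(CC)CC)[C@H]2[C@]1(COC3=O)[C@H](O[Si](CC)(CC)CC)CC[C@@]2(C)COC(=O)[C@H]21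
F4 | step 27 | 6,19-lactol of silyl ketene acetal 39 | C=CC[C@@H]1C[C@@H](O[Si](CC)(CC)CC)[C@H]2[C@]3(COC(O[Si](C)(C)C(C)(C)C)=C2C1)[C@H](O[Si](CC)(CC)CC)CC[C@@]4(C)CO[C@H](O)[C@@H]34
F5 | step 27 | C6 acetate of F4 | C=CC[C@@H]1C[C@@H](O[Si](CC)(CC)CC)[C@H]2[C@]3(COC(O[Si](C)(C)C(C)(C)C)=C2C1)[C@H](O[Si](CC)(CC)CC)CC[C@@]4(C)CO[C@H](OC(C)=O)[C@@H]34
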